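## Analysis of the target

The target is a daucane: a cyclopentane (ring A, C1–C2–C3–C4–C5) trans-fused through C1 and C5 to a seven-membered ring (ring B, C5–C6–C7–C8–C9–C10–C1). It has six stereocentres: the quaternary C1 (methyl, whose face is called β here), C4 (tertiary alcohol with isopropyl, OH β), C5 (H α), C6 (4-hydroxybenzoyloxy α, cis to H-5), and the epoxide carbons C8 (methyl) and C9, with the epoxide oxygen on the α face like the C6 oxygen. C1, C5, C4 and C6 are contiguous around the ring fusion; C8 and C9 are insulated from them by the methylene carbons C7 and C10 and have to be set by relay from C6. The sensitive groups are the trisubstituted epoxide (acid, and backside attack by the C4 hydroxyl), the tertiary alcohol (dehydration), and the aryl ester with its free phenol (base, nucleophiles, organometallic reagents), so these enter last. The hard points are the quaternary C1 at the fusion of a 5–7 system, a trans fusion that has little thermodynamic bias, and a fully substituted carbinol carbon next to it. The strategy rests on reading ring B as a two-carbon unit C5–C6 (an alkyne tied to C1 through C4, C3 and C2) plus a five-carbon unit C1–C10–C9–C8–C7 (a vinylcyclopropane whose ring carbon C9 carries a silyloxy group). The C9 oxygen is not in the target; it is the handle from which the C8–C9 double bond and then the epoxide are made, and the C4 carbonyl of the ynone is the site for the isopropyl group.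

## Retrosynthetic reasoning

**Ester C6–O bond (39 ⇐ 38 ⇐ 36 + 37).** The acyl–oxygen bond is cut first because neither the aryl ester nor the phenol would survive the organometallic, fluoride and hydride steps. The forward reaction has to acylate only the secondary C6 hydroxyl of 36 (the tertiary C4 hydroxyl is inert) and then free the phenol from its acetate without touching the benzoate or the epoxide.

**Epoxide C–O bonds (36 ⇐ 35).** The epoxide is removed next so that the acid-labile ring is carried through only two steps. It is placed before the esterification because the free C6 hydroxyl of 35 is homoallylic to C8=C9 and lies on the α face, so a metal-bound peroxide can be delivered to that face.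

**C9–H bond and alkene position (35 ⇐ 34 ⇐ 33 ⇐ 31 ⇐ 30).** The C8=C9 alkene is traced to an enol triflate and from there to the C9 ketone of 30. The forward sequence has to enolise toward C8 and not toward C10; the thermodynamic enol silane 31 does this, and the tertiary hydroxyl is capped in the same operation.

**C4–isopropyl bond (30 ⇐ 29 ⇐ 27 + 28).** Cutting this bond leaves a cyclopentanone in a rigid trans-fused bicycle whose β face is screened by the C5–C6 bond and the C1 methyl group. The C9 carbonyl is still masked as the silyl enol ether in 27, so only one ketone is exposed. The C6 hydroxyl is silylated because a β-alkoxide would invite retro-aldol cleavage.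

**C6–O and C5–H bonds (27 ⇐ 26 ⇐ 25 ⇐ 24).** The C6 oxygen and the C5 hydrogen are removed together, which leaves the enone of 24. Forward, boron is added to C6 from the face opposite the C1 methyl group, and C5 is equilibrated while the substituent on C6 is still boron, which cannot leave by β-elimination.

**C1–C5 and C6–C7 bonds (24 ⇐ 23, the key disconnection).** Cutting these two bonds opens ring A and ring B at once and returns the acyclic ynone 23. No other pair of cuts removes both rings and the quaternary carbon in one operation. Forward, rhodium has to open the cyclopropane at C9–C7, join C5 to C1 and C6 to C7, and transfer the configuration of the cyclopropane to C1.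

**C4–C5 bond of the ynone (23 ⇐ 22 ⇐ 20 + 21; 20 ⇐ 19 ⇐ 18 ⇐ 17).** The sensitive terminal ynone is made last, from aldehyde 20 and the two-carbon Grignard reagent 21 followed by oxidation. The aldehyde comes from the primary alcohol that is carried as a triethylsilyl ether.

**C9–C10 bond (17 ⇐ 4 + 13).** The cut is placed between the alkene and the cyclopropane because the cyclopropane configuration determines C1 in the key step. A carbenoid cyclopropanation of a silyl enol ether would give a racemic ring and therefore racemic C1 whatever ligand is on rhodium. Adding the alkenyl metal from 4 to cyclopropanone 16 (released from 13) sets C9 trans to the C8 methyl group by substrate control, and C8 comes from the chiral pool.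

**Cyclopropane C8–C9 bond and C7–C(sulfonyl) bond (13 ⇐ 10 ⇐ 9 ⇐ 5 + 6).** The three-membered ring is traced to sulfone 5 and epoxide 6. Opening at the unsubstituted epoxide carbon and ring closure with inversion at the carbinol carbon fix C8.

**C1–CH3 and C10–I bonds (4 ⇐ 3 ⇐ 1).** The E-trisubstituted alkene is traced to a terminal alkyne. Syn-carbometalation guarantees the geometry, which an olefination of a methyl ketone with a stabilised keto-phosphonate would not do reliably.

## Alternatives that were turned down

**Alternative 1:** The disconnection is at C1–CH3 and C5–C6 on a cyclopentenone. Forward, Me3Al adds to C1 of 3-allylcyclopent-2-en-1-one A1 under Cu(OTf)2 and a chiral phosphoramidite, and the aluminium enolate is trapped by 3-methylbut-3-enal A2 to give ketol A3.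
- For: three components are joined in one step, C1 is made catalytically, and ring-closing metathesis of A3 to hydroxy ketone A4 puts the C8=C9 alkene in place with no oxygen to remove at C9. On step count this route is clearly stronger, by perhaps ten steps.
- Against: in A3 the new C5–C6 bond must form cis to the new methyl group and trans to the allyl group, two substituents of similar size on one carbon, so the enolate faces are poorly differentiated. The carbinol C6 is set in the same step with no evident bias. A2 is a β,γ-unsaturated aldehyde that isomerises into conjugation under Lewis acidic aluminium. Five-membered enones are the weaker substrate class for this asymmetric addition. The β-hydroxy ketones A3 and A4 must then take an isopropyl nucleophile without retro-aldol cleavage.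
- Comparison: the chosen route is longer, but C1 is set by stereospecific transfer and C5/C6 are set after the bicycle exists, where the ring fusion gives a facial bias.

**Alternative 2:** The disconnection is at C3–C4, closing ring A last. Forward, SmI2 reduces the primary iodide of iodo ketone A5 and the carbon adds to the C4 ketone, held in a chelate with the C6 hydroxyl, to give A6 (the same compound as 35).
- For: the diol is delivered without protecting groups and C4 is set in the ring-closing step by a well-behaved five-membered Barbier closure. Its late stage is stronger than the chosen one, which needs steps 14 to 18 to go from the ketone to 35.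
- Against: A5 already contains the quaternary C1 next to C5, the C5/C6 relationship and a trisubstituted alkene in a seven-membered ring, so the key step solves only ring A and a second strategy is needed for a stereodefined cycloheptene. A5 is a β-hydroxy ketone with an epimerisable C5, exposed to Lewis acidic trivalent samarium. The sense of delivery from the chelate depends on the conformation of a flexible seven-membered ring. Simple ketone reduction competes at a hindered isopropyl ketone.
- Comparison: the chosen strategy builds both rings and C1 in one operation and leaves C4 to an addition onto a rigid trans-fused bicycle.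

**Alternative 3:** The disconnection is at C4–C5 by C–H insertion. Forward, Rh2(OAc)4 converts α-diazo ester A7 into a carbenoid at C5 that inserts into the oxygen-activated C4–H bond, giving cyclopentane A8 after equilibration at C5.
- For: C4 arrives with oxygen and isopropyl in place, and because insertion goes with retention its configuration can be taken from a simple secondary carbinol. On this point it is stronger than the chosen route, which relies on the facial selectivity of an organocerium addition. The 1,5-insertion is the favoured ring size.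
- Against: the C–H bond is tertiary and flanked by isopropyl and a bulky silyloxy group, the worst steric case for a dirhodium carbenoid. Insertion into the isopropyl methine (six-membered ring) and reaction with the allyl alkene compete. A7 needs two remote stereocentres (C1 and C4) set independently in an open chain. Ring B is still missing after the key step: the ester carbon of A8 has to become the C6 carbinol, a C7–C8 unit must be added and the seven-membered ring closed.
- Comparison: the chosen strategy makes the seven-membered ring in the same step as ring A and derives C1 from one inexpensive epoxide.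

Key step: step 11

Remarks on the chemistry:
- β is the face of the C1 methyl group and α the opposite face; C1–C10 numbering as in the analysis.
- BINAP is used as the enantiomer matched to the (1S,2R)-cyclopropane in step 11. Whichever way round the pairing is, the configuration of C1 does not change, because it is transferred from the cyclopropane.
- The configuration of the sulfonyl-bearing carbon in 10 to 13 is of no consequence.

## Route

Step 1
Reactants: 1 pent-4-yn-1-ol
Product: 3 (E)-5-iodo-4-methylpent-4-en-1-ol, via alkenylalane 2 (not isolated)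
Conditions: AlMe3 (3 equiv), Cp2ZrCl2 (0.25 equiv), CH2Cl2, 0 °C to rt; then iodine, THF, −30 to 0 °C
Reagents that add atoms: trimethylaluminium C[Al](C)C; iodine [I][I]
Why: Zirconium-catalysed methylalumination (Negishi carboalumination) adds methyl and aluminium syn across the terminal alkyne with aluminium on the terminal carbon, and iodinolysis with retention gives the E-iodide, which fixes the C1 methyl group and the C1=C10 geometry.

Step 2
Reactants: 3 (E)-5-iodo-4-methylpent-4-en-1-ol
Product: 4 triethyl{[(E)-5-iodo-4-methylpent-4-en-1-yl]oxy}silane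
Conditions: Et3SiCl, imidazole, CH2Cl2, 0 °C
Reagents that add atoms: chlorotriethylsilane CC[Si](Cl)(CC)CC
Why: Silylation removes the acidic proton before the iodine–lithium exchange; the triethylsilyl ether is chosen because mild acid later cleaves it in the presence of a tertiary tert-butyldimethylsilyl ether.

Step 3
Reactants: 5 methyl phenyl sulfone; 6 (S)-2-methyloxirane
Product: 9 (S)-4-(phenylsulfonyl)butan-2-yl 4-methylbenzenesulfonate, via lithiomethyl phenyl sulfone 7 (not isolated), via lithium alkoxide 8 (not isolated)
Conditions: n-BuLi, THF, −78 °C; 6, DMPU, −78 °C to rt; then TsCl, 0 °C to rt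
Reagents that add atoms: 4-methylbenzenesulfonyl chloride Cc1ccc(cc1)S(Cl)(=O)=O
Why: The α-sulfonyl carbanion opens the epoxide at its unsubstituted carbon (SN2, the stereocentre is not touched) and the lithium alkoxide is sulfonylated in the same flask, so the carbinol carbon carries a leaving group with its S configuration intact.

Step 4
Reactants: 9 (S)-4-(phenylsulfonyl)butan-2-yl 4-methylbenzenesulfonate
Product: 10 (1R,2R)-2-methylcyclopropyl phenyl sulfone
Conditions: LiN(i-Pr)2, THF, −78 to 0 °C
Reagents that add atoms: none
Why: Deprotonation α to the sulfone and intramolecular displacement of tosylate (3-exo-tet γ-elimination) close the cyclopropane with inversion at the methyl-bearing carbon, which becomes C8 with the R configuration.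

Step 5
Reactants: 10 (1R,2R)-2-methylcyclopropyl phenyl sulfone
Product: 13 (2R)-2-methyl-1-(phenylsulfonyl)cyclopropan-1-ol, via 1-lithiocyclopropyl sulfone 11 (not isolated), via trimethylsilyl ether 12 (not isolated)
Conditions: n-BuLi, THF, −78 °C; Me3SiOOSiMe3, −78 to 0 °C; then citric acid, MeOH/H2O
Reagents that add atoms: bis(trimethylsilyl) peroxide C[Si](C)(C)OO[Si](C)(C)C
Why: α-Lithiation of the cyclopropyl sulfone and electrophilic oxygen transfer from the silyl peroxide give the α-hydroxy sulfone, a known bench-stable cyclopropanone equivalent that does not collapse on its own because loss of sulfinate would create the strained ketone; C8 is not involved.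

Step 6
Reactants: 4 triethyl{[(E)-5-iodo-4-methylpent-4-en-1-yl]oxy}silane; 13 (2R)-2-methyl-1-(phenylsulfonyl)cyclopropan-1-ol
Product: 17 (1S,2R)-2-methyl-1-[(E)-2-methyl-5-(triethylsilyloxy)pent-1-en-1-yl]cyclopropan-1-ol, via alkenyllithium 14 (not isolated), via alkenylmagnesium bromide 15 (not isolated), via (R)-2-methylcyclopropanone 16 (not isolated)
Conditions: 4, t-BuLi (2 equiv), Et2O, −78 °C; MgBr2·OEt2, −78 to 0 °C; separately 13, MeMgBr (1 equiv), THF, −78 °C; combine, −78 to 0 °C; aq NH4Cl
Reagents that add atoms: none
Why: Iodine–lithium exchange and transmetalation keep the E geometry; the magnesium alkoxide of 13 expels benzenesulfinate to release cyclopropanone 16 in the presence of 15, and 1,2-addition to this very electrophilic carbonyl group (known organometallic addition to 1-sulfonylcyclopropanols) occurs from the face opposite the C8 methyl group, which sets C9 as S with the alkenyl group trans to the methyl group.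

Step 7
Reactants: 17 (1S,2R)-2-methyl-1-[(E)-2-methyl-5-(triethylsilyloxy)pent-1-en-1-yl]cyclopropan-1-ol
Product: 19 (E)-5-[(1S,2R)-1-(tert-butyldimethylsilyloxy)-2-methylcyclopropyl]-4-methylpent-4-en-1-ol, via bis-silyl ether 18 (not isolated)
Conditions: TBSOTf, 2,6-lutidine, CH2Cl2, −78 to 0 °C; then MeOH, PPTS, 0 °C to rt
Reagents that add atoms: tert-butyldimethylsilyl trifluoromethanesulfonate CC(C)(C)[Si](C)(C)OS(=O)(=O)C(F)(F)F
Why: The silyl triflate with a hindered pyridine base caps the tertiary vinylcyclopropanol before it can rearrange or ring-open, and methanol with a mild acid then solvolyses only the primary triethylsilyl ether, which is far more labile than a tertiary tert-butyldimethylsilyl ether.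

Step 8
Reactants: 19 (E)-5-[(1S,2R)-1-(tert-butyldimethylsilyloxy)-2-methylcyclopropyl]-4-methylpent-4-en-1-ol
Product: 20 (E)-5-[(1S,2R)-1-(tert-butyldimethylsilyloxy)-2-methylcyclopropyl]-4-methylpent-4-enal
Conditions: Dess–Martin periodinane, NaHCO3, CH2Cl2, 0 °C to rt
Reagents that add atoms: none
Why: Buffered Dess–Martin oxidation takes the primary alcohol to the aldehyde without acid that could open the siloxycyclopropane.

Step 9
Reactants: 20 (E)-5-[(1S,2R)-1-(tert-butyldimethylsilyloxy)-2-methylcyclopropyl]-4-methylpent-4-enal; 21 ethynylmagnesium bromide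
Product: 22 (E)-7-[(1S,2R)-1-(tert-butyldimethylsilyloxy)-2-methylcyclopropyl]-6-methylhept-6-en-1-yn-3-ol (both C3 epimers)
Conditions: THF, −78 to 0 °C; aq NH4Cl
Reagents that add atoms: none
Why: Grignard 1,2-addition to the aldehyde forms the C4–C5 bond; the carbinol centre is not controlled and need not be, because it is oxidised in the next step.

Step 10
Reactants: 22 (E)-7-[(1S,2R)-1-(tert-butyldimethylsilyloxy)-2-methylcyclopropyl]-6-methylhept-6-en-1-yn-3-ol
Product: 23 (E)-7-[(1S,2R)-1-(tert-butyldimethylsilyloxy)-2-methylcyclopropyl]-6-methylhept-6-en-1-yn-3-one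
Conditions: Dess–Martin periodinane, NaHCO3, CH2Cl2, 0 °C
Reagents that add atoms: none
Why: Buffered Dess–Martin oxidation of the propargylic alcohol gives the terminal ynone under neutral conditions; the product is used at once because terminal ynones are strong conjugate acceptors.

Step 11
Reactants: 23 (E)-7-[(1S,2R)-1-(tert-butyldimethylsilyloxy)-2-methylcyclopropyl]-6-methylhept-6-en-1-yn-3-one
Product: 24 (3aR,6R)-5-(tert-butyldimethylsilyloxy)-3a,6-dimethyl-3,3a,6,7-tetrahydroazulen-1(2H)-one
Conditions: [Rh(cod)2]BF4 (5 mol %), BINAP (6 mol %, matched enantiomer), ClCH2CH2Cl, 0.01 M, rt to 60 °C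
Reagents that add atoms: none
Why: The cationic bisphosphine complex of monovalent rhodium binds the C1=C10 alkene in the conformer that holds the ring carbons syn to the alkene and inserts into the cyclopropane bond C9–C7, the one without the methyl group, giving a rhodacyclohexene with C7 σ-bound and C9–C10–C1 as an allyl ligand; the silyloxy group on C9 eases this cleavage. The tethered ynone then inserts so that its internal carbon C5 bonds to the allyl terminus C1, which closes ring A as a five-membered ring through the three-atom tether C2–C3–C4 (exo closure onto the alkyne), and C(sp2)–C(sp3) reductive elimination joins C6 to C7 and closes the seven-membered ring B from an eight-membered rhodacycle. The closest known reaction type is the rhodium-catalysed intramolecular (5+2) cycloaddition of alkyne-tethered vinylcyclopropanes, including 1-oxygenated and ring-substituted ones. C1 is the only new stereocentre: rhodium can reach C7 only from the alkene face on which C7 lies and C5 is delivered to C1 from that same face, so the (1S,2R) configuration of the cyclopropane is transferred to R at C1, while C8 is carried through unchanged and C9 becomes trigonal. The step needs bond selectivity for C9–C7 over C9–C8, secured by the trans methyl group, which would be pressed against the metal in the other insertion. It also needs the intramolecular path to outrun alkyne oligomerisation, secured by the short tether and high dilution. The bisphosphine is the enantiomer that matches this substrate-controlled course.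

Step 12
Reactants: 24 (3aR,6R)-5-(tert-butyldimethylsilyloxy)-3a,6-dimethyl-3,3a,6,7-tetrahydroazulen-1(2H)-one
Product: 26 (3aR,6R,8S,8aS)-5-(tert-butyldimethylsilyloxy)-8-hydroxy-3a,6-dimethyl-3,3a,6,7,8,8a-hexahydroazulen-1(2H)-one, via pinacol boronate 25 (not isolated)
Conditions: B2pin2, CuCl (5 mol %), Xantphos (5 mol %), NaOt-Bu (10 mol %), MeOH (2 equiv), THF, rt; DBU, rt; then NaBO3·4H2O, THF/H2O, 0 °C to rt
Reagents that add atoms: bis(pinacolato)diboron (boron of 25) CC1(C)OB(OC1(C)C)B1OC(C)(C)C(C)(C)O1; sodium perborate (oxygen of 26) [Na+].[O-]OB=O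
Why: A copper boryl species adds boron to the β-carbon C6 of the enone (copper-catalysed conjugate borylation) from the α face, opposite the C1 methyl group, and methanol protonates the enolate; DBU is expected to equilibrate C5 at the boronate stage, where neither retro-aldol cleavage nor β-elimination is possible, toward the trans ring fusion with the C6 substituent anti to C4, and perborate oxidation replaces boron by hydroxyl with retention.

Step 13
Reactants: 26 (3aR,6R,8S,8aS)-5-(tert-butyldimethylsilyloxy)-8-hydroxy-3a,6-dimethyl-3,3a,6,7,8,8a-hexahydroazulen-1(2H)-one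
Product: 27 (3aR,6R,8S,8aS)-5,8-bis(tert-butyldimethylsilyloxy)-3a,6-dimethyl-3,3a,6,7,8,8a-hexahydroazulen-1(2H)-one
Conditions: TBSOTf, 2,6-lutidine, CH2Cl2, −78 °C
Reagents that add atoms: tert-butyldimethylsilyl trifluoromethanesulfonate CC(C)(C)[Si](C)(C)OS(=O)(=O)C(F)(F)F
Why: O-Silylation at low temperature is faster than enolisation of the ketone and removes the β-hydroxyl proton, which blocks retro-aldol cleavage in the organometallic step.

Step 14
Reactants: 27 (3aR,6R,8S,8aS)-5,8-bis(tert-butyldimethylsilyloxy)-3a,6-dimethyl-3,3a,6,7,8,8a-hexahydroazulen-1(2H)-one; 28 isopropylmagnesium chloride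
Product: 30 (1R,3aR,6R,8S,8aS)-8-(tert-butyldimethylsilyloxy)-1-hydroxy-3a,6-dimethyl-1-(propan-2-yl)octahydroazulen-5(1H)-one, via enol ether carbinol 29 (not isolated)
Conditions: CeCl3 (dried), 28, THF, −78 °C; 27, −78 to −20 °C; then HCl (1 M, aq), THF, 0 °C
Reagents that add atoms: none
Why: The organocerium reagent is nucleophilic but weakly basic, which suppresses enolisation (and with it β-elimination of the C6 silyloxy group) and β-hydride reduction, and it attacks the C4 carbonyl from the α face that carries only H-5, because the β face is screened by the C5–C6 bond and the C1 methyl group, so the hydroxyl ends up β. Dilute acid in the work-up then hydrolyses the silyl enol ether, far more labile than the secondary silyl ether, to the C9 ketone by protonation at C10.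

Step 15
Reactants: 30 (1R,3aR,6R,8S,8aS)-8-(tert-butyldimethylsilyloxy)-1-hydroxy-3a,6-dimethyl-1-(propan-2-yl)octahydroazulen-5(1H)-one
Product: 31 tert-butyl{[(3R,3aS,4S,8aR)-6,8a-dimethyl-3-(propan-2-yl)-3,7-bis(trimethylsilyloxy)-1,2,3,3a,4,5,8,8a-octahydroazulen-4-yl]oxy}dimethylsilane
Conditions: Me3SiI, (Me3Si)2NH, CH2Cl2, −20 °C to rt
Reagents that add atoms: iodotrimethylsilane C[Si](C)(C)I; hexamethyldisilazane C[Si](C)(C)N[Si](C)(C)C
Why: Iodotrimethylsilane with hexamethyldisilazane silylates under equilibrating conditions and gives the more substituted (thermodynamic) enol silane, here the tetrasubstituted C8=C9 isomer; the tertiary C4 hydroxyl is capped in the same operation and the C8 stereocentre, no longer needed, is erased.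

Step 16
Reactants: 31 tert-butyl{[(3R,3aS,4S,8aR)-6,8a-dimethyl-3-(propan-2-yl)-3,7-bis(trimethylsilyloxy)-1,2,3,3a,4,5,8,8a-octahydroazulen-4-yl]oxy}dimethylsilane
Product: 33 (3R,3aS,4S,8aR)-4-(tert-butyldimethylsilyloxy)-6,8a-dimethyl-3-(propan-2-yl)-3-(trimethylsilyloxy)-1,2,3,3a,4,5,8,8a-octahydroazulen-7-yl trifluoromethanesulfonate, via lithium enolate 32 (not isolated)
Conditions: MeLi, THF, 0 °C; then PhNTf2, −78 °C to rt
Reagents that add atoms: N-phenylbis(trifluoromethanesulfonimide) O=S(=O)(N(c1ccccc1)S(=O)(=O)C(F)(F)F)C(F)(F)F
Why: MeLi cleaves the trimethylsilyl enol ether regiospecifically to the lithium enolate without touching the alkyl silyl ethers, and O-sulfonylation fixes the double bond at C8=C9 as the enol triflate.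

Step 17
Reactants: 33 (3R,3aS,4S,8aR)-4-(tert-butyldimethylsilyloxy)-6,8a-dimethyl-3-(propan-2-yl)-3-(trimethylsilyloxy)-1,2,3,3a,4,5,8,8a-octahydroazulen-7-yl trifluoromethanesulfonate
Product: 34 tert-butyl{[(3R,3aS,4S,8aR)-6,8a-dimethyl-3-(propan-2-yl)-3-(trimethylsilyloxy)-1,2,3,3a,4,5,8,8a-octahydroazulen-4-yl]oxy}dimethylsilane
Conditions: Pd(OAc)2 (5 mol %), PPh3 (10 mol %), HCO2H, n-Bu3N, DMF, 60 °C
Reagents that add atoms: none
Why: Palladium-catalysed formate reduction of the enol triflate (oxidative addition to zerovalent palladium, formate exchange, loss of CO2, C–H reductive elimination) replaces the triflate by hydrogen and leaves the double bond at C8=C9.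

Step 18
Reactants: 34 tert-butyl{[(3R,3aS,4S,8aR)-6,8a-dimethyl-3-(propan-2-yl)-3-(trimethylsilyloxy)-1,2,3,3a,4,5,8,8a-octahydroazulen-4-yl]oxy}dimethylsilane
Product: 35 (3R,3aS,4S,8aR)-6,8a-dimethyl-3-(propan-2-yl)-1,2,3,3a,4,5,8,8a-octahydroazulene-3,4-diol
Conditions: n-Bu4NF, THF, rt to 50 °C
Reagents that add atoms: none
Why: Fluoride cleaves both silyl ethers through the strong Si–F bond and gives the 4,6-diol; nothing else in 34 responds to fluoride.

Step 19
Reactants: 35 (3R,3aS,4S,8aR)-6,8a-dimethyl-3-(propan-2-yl)-1,2,3,3a,4,5,8,8a-octahydroazulene-3,4-diol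
Product: 36 diol 8α,9α-epoxide, (1R,4R,5S,6S,8R,9S) in the C1–C10 numbering
Conditions: VO(acac)2 (5 mol %), t-BuOOH, CH2Cl2, 0 °C to rt
Reagents that add atoms: tert-butyl hydroperoxide CC(C)(C)OO
Why: In this vanadium-catalysed directed epoxidation the homoallylic C6 hydroxyl binds the metal and delivers the peroxide oxygen to the α face of C8=C9, on which it sits, setting C8 and C9; the tertiary C4 hydroxyl is more remote and on the other face.

Step 20
Reactants: 36 diol 8α,9α-epoxide; 37 4-acetoxybenzoyl chloride
Product: 38 diol 8α,9α-epoxide 6-O-(4-acetoxybenzoate)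
Conditions: Et3N, DMAP, CH2Cl2, 0 °C to rt
Reagents that add atoms: none
Why: DMAP-catalysed acylation esterifies the only acylable hydroxyl, the secondary C6–OH; the tertiary C4–OH is inert and the amine base keeps the medium free of acid that would open the epoxide.

Step 21
Reactants: 38 diol 8α,9α-epoxide 6-O-(4-acetoxybenzoate)
Product: 39 target
Conditions: pyrrolidine (1.5 equiv), CH2Cl2, 0 °C
Reagents that add atoms: none
Why: Aminolysis cleaves the aryl acetate, an activated phenyl ester, much faster than the hindered secondary alkyl benzoate, and the trisubstituted epoxide is not attacked by the amine at 0 °C.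

## Compound list

1 | pent-4-yn-1-ol | C#CCCCO | starting material
2 | dimethyl[(E)-5-(dimethylaluminooxy)-2-methylpent-1-en-1-yl]alane | C[Al](C)/C=C(\C)CCCO[Al](C)C | intermediate
3 | (E)-5-iodo-4-methylpent-4-en-1-ol | OCCC/C(C)=C/I | intermediate
4 | triethyl{[(E)-5-iodo-4-methylpent-4-en-1-yl]oxy}silane | CC[Si](CC)(CC)OCCC/C(C)=C/I | intermediate
5 | methyl phenyl sulfone | CS(=O)(=O)c1ccccc1 | starting material
6 | (S)-2-methyloxirane | C[C@H]1CO1 | starting material
7 | lithiomethyl phenyl sulfone | [Li]CS(=O)(=O)c1ccccc1 | intermediate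
8 | lithium (S)-4-(phenylsulfonyl)butan-2-olate | C[C@H]([O-])CCS(=O)(=O)c1ccccc1.[Li+] | intermediate
9 | (S)-4-(phenylsulfonyl)butan-2-yl 4-methylbenzenesulfonate | C[C@H](OS(=O)(=O)c1ccc(C)cc1)CCS(=O)(=O)c1ccccc1 | intermediate
10 | (1R,2R)-2-methylcyclopropyl phenyl sulfone | C[C@@H]1C[C@H]1S(=O)(=O)c1ccccc1 | intermediate
11 | [(2R)-2-methyl-1-(phenylsulfonyl)cyclopropyl]lithium | C[C@@H]1CC1([Li])S(=O)(=O)c1ccccc1 | intermediate
12 | trimethyl{[(2R)-2-methyl-1-(phenylsulfonyl)cyclopropyl]oxy}silane | C[C@@H]1CC1(O[Si](C)(C)C)S(=O)(=O)c1ccccc1 | intermediate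
13 | (2R)-2-methyl-1-(phenylsulfonyl)cyclopropan-1-ol (either C1 epimer) | C[C@@H]1CC1(O)S(=O)(=O)c1ccccc1 | intermediate
14 | [(E)-2-methyl-5-(triethylsilyloxy)pent-1-en-1-yl]lithium | CC[Si](CC)(CC)OCCC/C(C)=C/[Li] | intermediate
15 | [(E)-2-methyl-5-(triethylsilyloxy)pent-1-en-1-yl]magnesium bromide | CC[Si](CC)(CC)OCCC/C(C)=C/[Mg]Br | intermediate
16 | (R)-2-methylcyclopropan-1-one | C[C@@H]1CC1=O | intermediate
17 | (1S,2R)-2-methyl-1-[(E)-2-methyl-5-(triethylsilyloxy)pent-1-en-1-yl]cyclopropan-1-ol | CC[Si](CC)(CC)OCCC/C(C)=C/[C@]1(O)C[C@H]1C | intermediate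
18 | tert-butyldimethyl{[(1S,2R)-2-methyl-1-((E)-2-methyl-5-(triethylsilyloxy)pent-1-en-1-yl)cyclopropyl]oxy}silane | CC[Si](CC)(CC)OCCC/C(C)=C/[C@]1(O[Si](C)(C)C(C)(C)C)C[C@H]1C | intermediate
19 | (E)-5-[(1S,2R)-1-(tert-butyldimethylsilyloxy)-2-methylcyclopropyl]-4-methylpent-4-en-1-ol | OCCC/C(C)=C/[C@]1(O[Si](C)(C)C(C)(C)C)C[C@H]1C | intermediate
20 | (E)-5-[(1S,2R)-1-(tert-butyldimethylsilyloxy)-2-methylcyclopropyl]-4-methylpent-4-enal | O=CCC/C(C)=C/[C@]1(O[Si](C)(C)C(C)(C)C)C[C@H]1C | intermediate
21 | ethynylmagnesium bromide | C#C[Mg]Br | starting material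
22 | (E)-7-[(1S,2R)-1-(tert-butyldimethylsilyloxy)-2-methylcyclopropyl]-6-methylhept-6-en-1-yn-3-ol (C3 epimers) | C#CC(O)CC/C(C)=C/[C@]1(O[Si](C)(C)C(C)(C)C)C[C@H]1C | intermediate
23 | (E)-7-[(1S,2R)-1-(tert-butyldimethylsilyloxy)-2-methylcyclopropyl]-6-methylhept-6-en-1-yn-3-one | C#CC(=O)CC/C(C)=C/[C@]1(O[Si](C)(C)C(C)(C)C)C[C@H]1C | intermediate
24 | (3aR,6R)-5-(tert-butyldimethylsilyloxy)-3a,6-dimethyl-3,3a,6,7-tetrahydroazulen-1(2H)-one | O=C1CC[C@]2(C)C=C(O[Si](C)(C)C(C)(C)C)[C@H](C)CC=C12 | intermediate
25 | (3aR,6R,8S,8aR)-5-(tert-butyldimethylsilyloxy)-3a,6-dimethyl-8-(4,4,5,5-tetramethyl-1,3,2-dioxaborolan-2-yl)-3,3a,6,7,8,8a-hexahydroazulen-1(2H)-one | O=C1CC[C@]2(C)C=C(O[Si](C)(C)C(C)(C)C)[C@H](C)C[C@H](B3OC(C)(C)C(C)(C)O3)[C@H]21 | intermediate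
26 | (3aR,6R,8S,8aS)-5-(tert-butyldimethylsilyloxy)-8-hydroxy-3a,6-dimethyl-3,3a,6,7,8,8a-hexahydroazulen-1(2H)-one | O=C1CC[C@]2(C)C=C(O[Si](C)(C)C(C)(C)C)[C@H](C)C[C@H](O)[C@H]21 | intermediate
27 | (3aR,6R,8S,8aS)-5,8-bis(tert-butyldimethylsilyloxy)-3a,6-dimethyl-3,3a,6,7,8,8a-hexahydroazulen-1(2H)-one | O=C1CC[C@]2(C)C=C(O[Si](C)(C)C(C)(C)C)[C@H](C)C[C@H](O[Si](C)(C)C(C)(C)C)[C@H]21 | intermediate
28 | isopropylmagnesium chloride | CC(C)[Mg]Cl | starting material
29 | (3R,3aS,4S,6R,8aR)-4,7-bis(tert-butyldimethylsilyloxy)-6,8a-dimethyl-3-(propan-2-yl)-1,2,3,3a,4,5,6,8a-octahydroazulen-3-ol | CC(C)[C@]1(O)CC[C@]2(C)C=C(O[Si](C)(C)C(C)(C)C)[C@H](C)C[C@H](O[Si](C)(C)C(C)(C)C)[C@H]21 | intermediate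
30 | (1R,3aR,6R,8S,8aS)-8-(tert-butyldimethylsilyloxy)-1-hydroxy-3a,6-dimethyl-1-(propan-2-yl)octahydroazulen-5(1H)-one | CC(C)[C@]1(O)CC[C@]2(C)CC(=O)[C@H](C)C[C@H](O[Si](C)(C)C(C)(C)C)[C@H]21 | intermediate
31 | tert-butyl{[(3R,3aS,4S,8aR)-6,8a-dimethyl-3-(propan-2-yl)-3,7-bis(trimethylsilyloxy)-1,2,3,3a,4,5,8,8a-octahydroazulen-4-yl]oxy}dimethylsilane | CC(C)[C@]1(O[Si](C)(C)C)CC[C@]2(C)CC(O[Si](C)(C)C)=C(C)C[C@H](O[Si](C)(C)C(C)(C)C)[C@H]21 | intermediate
32 | lithium (3R,3aS,4S,8aR)-4-(tert-butyldimethylsilyloxy)-6,8a-dimethyl-3-(propan-2-yl)-3-(trimethylsilyloxy)-1,2,3,3a,4,5,8,8a-octahydroazulen-7-olate | CC(C)[C@]1(O[Si](C)(C)C)CC[C@]2(C)CC([O-])=C(C)C[C@H](O[Si](C)(C)C(C)(C)C)[C@H]21.[Li+] | intermediate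
33 | (3R,3aS,4S,8aR)-4-(tert-butyldimethylsilyloxy)-6,8a-dimethyl-3-(propan-2-yl)-3-(trimethylsilyloxy)-1,2,3,3a,4,5,8,8a-octahydroazulen-7-yl trifluoromethanesulfonate | CC(C)[C@]1(O[Si](C)(C)C)CC[C@]2(C)CC(OS(=O)(=O)C(F)(F)F)=C(C)C[C@H](O[Si](C)(C)C(C)(C)C)[C@H]21 | intermediate
34 | tert-butyl{[(3R,3aS,4S,8aR)-6,8a-dimethyl-3-(propan-2-yl)-3-(trimethylsilyloxy)-1,2,3,3a,4,5,8,8a-octahydroazulen-4-yl]oxy}dimethylsilane | CC(C)[C@]1(O[Si](C)(C)C)CC[C@]2(C)CC=C(C)C[C@H](O[Si](C)(C)C(C)(C)C)[C@H]21 | intermediate
35 | (3R,3aS,4S,8aR)-6,8a-dimethyl-3-(propan-2-yl)-1,2,3,3a,4,5,8,8a-octahydroazulene-3,4-diol | CC(C)[C@]1(O)CC[C@]2(C)CC=C(C)C[C@H](O)[C@H]21 | intermediate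
36 | diol 8α,9α-epoxide, (1R,4R,5S,6S,8R,9S) in the C1–C10 numbering | CC(C)[C@]1(O)CC[C@]2(C)C[C@@H]3O[C@]3(C)C[C@H](O)[C@H]21 | intermediate
37 | 4-acetoxybenzoyl chloride | CC(=O)Oc1ccc(cc1)C(Cl)=O | starting material
38 | diol 8α,9α-epoxide 6-O-(4-acetoxybenzoate) | CC(C)[C@]1(O)CC[C@]2(C)C[C@@H]3O[C@]3(C)C[C@H](OC(=O)c3ccc(OC(C)=O)cc3)[C@H]21 | intermediate
39 | target | CC(C)[C@]1(O)CC[C@]2(C)C[C@@H]3O[C@]3(C)C[C@H](OC(=O)c3ccc(O)cc3)[C@H]21 | target

## Step count and least certain steps

Total: 21 steps. Longest linear sequence: 19 steps (steps 3, 4, 5, then 6 to 21, from 5 and 6); the other branch (steps 1, 2, then 6 to 21) is 18 steps.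

**Step 11, the key step.** The terminal ynone may oligomerise or decay at the cationic metal before the intramolecular insertion, or the metal may insert into the methyl-bearing cyclopropane bond, which would shift the methyl group to C7. The fallback sets out from propargylic alcohol 22 and comes back at 24. The cycloaddition is run on the less electrophilic alkynol with the neutral catalyst [Rh(CO)2Cl]2 in toluene to give the bicyclic dienol F1 (both carbinol epimers). Its allylic alcohol is then oxidised with MnO2 to 24, so the enone is created after the rings.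

**Step 6.** The free cyclopropanone may self-condense or ring-open before the alkenyl reagent adds, the alkenyl reagent may be quenched by the hydroxy sulfone, or facial selectivity at the small ring may be incomplete. The fallback sets out from 4 and comes back at 18. Iodine–lithium exchange and acylation with N-methoxy-N-methylpropanamide give the E-enone F2. TBSOTf and Et3N give the (2Z,4E)-siloxydiene F3. A catalytic asymmetric Simmons–Smith cyclopropanation of the electron-rich enol ether alkene (Et2Zn, CH2I2, chiral dipeptide ligand) gives 18, with the methyl group trans to the alkenyl group by the stereospecificity of the carbenoid addition.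

**Step 12.** The C5 equilibrium may not settle on the trans-fused epimer, boron delivery may be insufficiently face-selective, or the silyl enol ether may be hydrolysed during the oxidation. The fallback sets out from 24 and comes back at 26. Nucleophilic epoxidation of the enone (t-BuOOH, DBU) from the face opposite the C1 methyl group gives the α-epoxy ketone F4. SmI2 in THF/MeOH at −78 °C cleaves the Cα–O bond, and the samarium enolate is protonated at C5 under kinetic control from the side of the neighbouring C6 alkoxide, to give 26.

**Step 14.** The ketone may be enolised, with loss of the C6 silyloxy group by β-elimination, or reduced by β-hydride transfer from the branched reagent. The fallback sets out from 27 and comes back at 29. Isopropenylmagnesium bromide with CeCl3, an sp2 nucleophile without β-hydrogen on a saturated carbon and with less bulk, gives the isopropenyl carbinol F5. Hydrogenation of its 1,1-disubstituted alkene over RhCl(PPh3)3, which leaves the trisubstituted silyl enol ether alone, gives 29.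

**Step 15 (and with it step 16).** Silylation may occur partly toward C10, which would place the final alkene at C9–C10. The fallback sets out from 30 and comes back at 35. Dehydrogenation with IBX can occur only toward C7, because C1 carries no hydrogen, and gives the enone F6. Condensation with 4-methylbenzenesulfonohydrazide gives the tosylhydrazone F7. Reduction with catecholborane and then NaOAc·3H2O with warming moves the double bond to C8=C9 through the 1,5-hydrogen shift of the allylic diazene and gives the C6 silyl ether F8. n-Bu4NF then gives 35.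

## Further compounds

F1 | step 11 | (3aR,6R)-5-(tert-butyldimethylsilyloxy)-3a,6-dimethyl-1,2,3,3a,6,7-hexahydroazulen-1-ol (C1 epimers) | OC1CC[C@]2(C)C=C(O[Si](C)(C)C(C)(C)C)[C@H](C)CC=C12
F2 | step 6 | (E)-5-methyl-8-(triethylsilyloxy)oct-4-en-3-one | CCC(=O)/C=C(\C)CCCO[Si](CC)(CC)CC
F3 | step 6 | tert-butyldimethyl{[(2Z,4E)-5-methyl-8-(triethylsilyloxy)octa-2,4-dien-3-yl]oxy}silane | C/C=C(O[Si](C)(C)C(C)(C)C)/C=C(\C)CCCO[Si](CC)(CC)CC
F4 | step 12 | 5α,6α-epoxide of 24 (C1–C10 numbering; oxirane across C5–C6) | O=C1CC[C@]2(C)C=C(O[Si](C)(C)C(C)(C)C)[C@H](C)C[C@@H]3O[C@]123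
F5 | step 14 | isopropenyl analogue of 29 (prop-1-en-2-yl in place of propan-2-yl at C4) | CC(=C)[C@]1(O)CC[C@]2(C)C=C(O[Si](C)(C)C(C)(C)C)[C@H](C)C[C@H](O[Si](C)(C)C(C)(C)C)[C@H]21
F6 | step 15 | C7=C8 enone of 30 | CC(C)[C@]1(O)CC[C@]2(C)CC(=O)C(C)=C[C@H](O[Si](C)(C)C(C)(C)C)[C@H]21
F7 | step 15 | 4-methylbenzenesulfonylhydrazone of F6 | CC(C)[C@]1(O)CC[C@]2(C)CC(=NNS(=O)(=O)c3ccc(C)cc3)C(C)=C[C@H](O[Si](C)(C)C(C)(C)C)[C@H]21
F8 | step 15 | 6-O-tert-butyldimethylsilyl ether of 35 | CC(C)[C@]1(O)CC[C@]2(C)CC=C(C)C[C@H](O[Si](C)(C)C(C)(C)C)[C@H]21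
A1 | alternative 1 | 3-allylcyclopent-2-en-1-one | O=C1C=C(CC=C)CC1
A2 | alternative 1 | 3-methylbut-3-enal | CC(=C)CC=O
A3 | alternative 1 | 3-allyl-2-(1-hydroxy-3-methylbut-3-enyl)-3-methylcyclopentan-1-one | O=C1CC[C@](C)(CC=C)[C@H]1[C@@H](O)CC(C)=C
A4 | alternative 1 | (3aR,8S,8aS)-8-hydroxy-3a,6-dimethyl-3,3a,4,7,8,8a-hexahydroazulen-1(2H)-one | O=C1CC[C@]2(C)CC=C(C)C[C@H](O)[C@H]21
A5 | alternative 2 | 1-[2-hydroxy-7-(2-iodoethyl)-4,7-dimethylcyclohept-4-en-1-yl]-2-methylpropan-1-one | CC(C)C(=O)[C@@H]1[C@@H](O)CC(C)=CC[C@@]1(C)CCI
A6 | alternative 2 | (3R,3aS,4S,8aR)-6,8a-dimethyl-3-(propan-2-yl)-1,2,3,3a,4,5,8,8a-octahydroazulene-3,4-diol (identical with 35) | CC(C)[C@]1(O)CC[C@]2(C)CC=C(C)C[C@H](O)[C@H]21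
A7 | alternative 3 | methyl 3-allyl-6-(tert-butyldimethylsilyloxy)-2-diazo-3,7-dimethyloctanoate | COC(=O)C(=[N+]=[N-])[C@@](C)(CC=C)CC[C@@H](O[Si](C)(C)C(C)(C)C)C(C)C
A8 | alternative 3 | methyl 5-allyl-2-(tert-butyldimethylsilyloxy)-5-methyl-2-(propan-2-yl)cyclopentane-1-carboxylate | CC(C)[C@]1(O[Si](C)(C)C(C)(C)C)CC[C@](C)(CC=C)[C@H]1C(=O)OC
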